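- Retrosynthetic cuts, in order: the acetyl–ring bond; the bond from the bridging CH2 to the trione ring; both bonds to the ring carbonyl carbon lying between the bridge-bearing and the acetyl-bearing ring carbons; the geranyl–quaternary carbon bond. On the aromatic half: the aryl–CH2 bond, the pyran ring and the butanoyl–aryl bond.
- Enabling feature: that ring carbonyl carbon of the six-membered trione ring is an isolated one-carbon unit. Without it the ring reduces to a symmetrical 3,3-disubstituted pentane-2,4-dione that already holds the methyl/geranyl quaternary carbon, so the ring can be closed by inserting a carbonyl between the two acetyl methyl carbons.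
- Forward order: geranylation, then the trione ring by [5+1] double acylation. Separately, phloroglucinol is acylated, the pyran ring of the chromene is closed and C6 is aminomethylated. The halves are joined through the CH2 bridge in a one-pot sulfinate-relay coupling, and the acetyl group goes on last.
- Stereochemistry: the only stereocentre (the quaternary ring carbon, R in the target) is set when a chiral squaramide directs the chromene quinone methide to one of the two enantiotopic enol carbons of the achiral trione. The E-alkene comes in with geranyl bromide.

Key step: step 2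

Assumption: the sense of induction in step 6 cannot be predicted with confidence. The squaramide is defined as the pseudoenantiomer, quinine- or quinidine-derived, that leads to (4S)-18.
Remark: trione-derived compounds are written as one enol tautomer. The descriptor at the quaternary carbon is S in 18 and R in 21 only because the acetyl group changes the CIP ranking; the spatial arrangement is the same. Geranyl = (2E)-3,7-dimethylocta-2,6-dien-1-yl.

**Step 1**
Reactants: 1 3-methylpentane-2,4-dione; 2 geranyl bromide [(2E)-1-bromo-3,7-dimethylocta-2,6-diene]
Product: 3 3-geranyl-3-methylpentane-2,4-dione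
Conditions: K2CO3, acetone, reflux
Reagents that add atoms: none
Why: C-alkylation of the stabilised diketone enolate by a primary allylic bromide (SN2) is standard, the soft electrophile favours carbon over oxygen, the E-alkene is untouched, and carbonate in acetone is too weak a nucleophile to cause retro-Claisen cleavage.

**Step 2**
Reactants: 3 3-geranyl-3-methylpentane-2,4-dione; 4 dimethyl carbonate
Product: 7 2-geranyl-2-methylcyclohexane-1,3,5-trione, via dilithium bis-enolate 5 (not isolated), via beta-keto ester 6 (not isolated)
Conditions: LiN(SiMe3)2 (3.3 equiv), THF, −78 to 0 °C; (MeO)2CO (1.05 equiv, slow addition), 0 to 60 °C; then 1 M HCl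
Reagents that add atoms: none
Why: Because the carbon between the two carbonyls of 3 is quaternary, the amide base can only deprotonate the two acetyl methyl groups and gives bis-enolate 5; one enolate carbon attacks the carbonate to give beta-keto ester 6 (held as its enolate by the third equivalent of base), and the remaining methyl ketone enolate then attacks the ester carbonyl and expels methoxide, so both bonds to the new ring carbonyl carbon form in one flask. The closest known reactions are the Claisen condensation of ketone enolates with dialkyl carbonates and the Dieckmann-type closure of keto ester enolates to cyclic 1,3-diones and 1,3,5-triones. The six-membered ring closes in a 6-(enolendo)-exo-trig mode. No stereocentre results: 7 has a mirror plane through the quaternary carbon and the new carbonyl, and the stereocentre of racemic 6 vanishes on closure. The step needs C- over O-acylation and must avoid methoxide-induced retro-Claisen cleavage; excess non-nucleophilic base keeps every ketone as its enolate (cleavage would have to expel a dianion), any O-acylated species is itself an acyl donor that funnels to the C-acylated product, and slow addition of one equivalent of carbonate favours ring closure over a second intermolecular acylation. The product is a vinylogous acid that ends as its delocalised anion, which makes the sequence irreversible until the acidic work-up.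

**Step 3**
Reactants: 8 phloroglucinol; 9 butanoyl chloride
Product: 10 1-(2,4,6-trihydroxyphenyl)butan-1-one
Conditions: AlCl3 (4 equiv), PhNO2/CH2Cl2, 0 to 50 °C; then ice/aq. HCl
Reagents that add atoms: none
Why: Friedel–Crafts acylation of phloroglucinol should stop after one acyl group because the first, aluminium-chelated acyl group deactivates the ring.

**Step 4**
Reactants: 10 1-(2,4,6-trihydroxyphenyl)butan-1-one; 11 3-methylbut-2-enal
Product: 13 1-(5,7-dihydroxy-2,2-dimethyl-2H-chromen-8-yl)butan-1-one, via oxatriene 12 (not isolated)
Conditions: ethylenediammonium diacetate (20 mol%), 11 (1.05 equiv), toluene, 100 °C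
Reagents that add atoms: none
Why: Knoevenagel-type condensation of the enal at a free ring carbon gives quinone methide (1-oxatriene) 12, which closes by oxa-6π electrocyclisation through the oxygen ortho to the butanoyl group to give 13, the 6-butanoyl regioisomer from closure through the para oxygen being an expected by-product to be removed by chromatography.

**Step 5**
Reactants: 13 1-(5,7-dihydroxy-2,2-dimethyl-2H-chromen-8-yl)butan-1-one; 14 N,N-dimethylmethyleneiminium iodide
Product: 15 1-{6-[(dimethylamino)methyl]-5,7-dihydroxy-2,2-dimethyl-2H-chromen-8-yl}butan-1-one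
Conditions: CH2Cl2, rt; aq. NaHCO3 work-up
Reagents that add atoms: none
Why: Mannich reaction (aromatic aminomethylation) in which the preformed iminium salt attacks the only unsubstituted ring carbon, C6, which lies between two hydroxy groups and is by far the most nucleophilic site.

**Step 6**
Reactants: 15 1-{6-[(dimethylamino)methyl]-5,7-dihydroxy-2,2-dimethyl-2H-chromen-8-yl}butan-1-one; 7 2-geranyl-2-methylcyclohexane-1,3,5-trione
Product: 18 (4S)-2-[(8-butanoyl-5,7-dihydroxy-2,2-dimethyl-2H-chromen-6-yl)methyl]-4-geranyl-3,5-dihydroxy-4-methylcyclohexa-2,5-dien-1-one, via o-quinone methide 16 (not isolated), via sulfone 17 (not isolated)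
Conditions: (a) sodium p-toluenesulfinate (1.5 equiv), AcOH (2 equiv), toluene/H2O, 60 °C; aqueous layer drained, toluene layer washed with water; (b) 7 (1.3 equiv), N-[3,5-bis(trifluoromethyl)phenyl]squaramide derived from 9-amino-9-deoxyepiquinine or 9-amino-9-deoxyepiquinidine (10 mol%, whichever of the two is required for (4S)-18), aq. NaHCO3, 0 °C; then 1 M HCl
Reagents that add atoms: none
Why: Proposed new method: in the acidic first stage the protonated amine of 15 leaves to give o-quinone methide 16, which the soft sulfinate traps at sulfur as the neutral, toluene-soluble sulfone 17 (the known elimination–addition of phenolic Mannich bases), so that dimethylamine is removed with the aqueous phase before the chiral stage; bicarbonate then slowly unmasks 16 again from 17 while the trione enters toluene as the enolate ion-paired with the protonated quinuclidine of the catalyst, whose squaramide NH groups bind the quinone methide carbonyl, and in this chiral pocket only one of the two enantiotopic enol carbons of the mirror-symmetric enolate can reach the exocyclic CH2, so the Michael addition turns the prochiral quaternary carbon into the stereocentre under catalyst control; the closest known reactions are squaramide-catalysed conjugate additions of cyclic 1,3-diones to o-quinone methides released in situ from 2-(sulfonylmethyl)phenols and catalytic desymmetrisations of 4,4-disubstituted cyclohexa-2,5-dienones, the new element being that the stereocentre set is the remote quaternary carbon and not the benzylic one.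

**Step 7**
Reactants: 18 (4S)-2-[(8-butanoyl-5,7-dihydroxy-2,2-dimethyl-2H-chromen-6-yl)methyl]-4-geranyl-3,5-dihydroxy-4-methylcyclohexa-2,5-dien-1-one; 19 acetic acid
Product: 21 (4R)-2-acetyl-6-[(8-butanoyl-5,7-dihydroxy-2,2-dimethyl-2H-chromen-6-yl)methyl]-4-geranyl-3,5-dihydroxy-4-methylcyclohexa-2,5-dien-1-one, via enol acetate 20 (not isolated)
Conditions: AcOH (1.05 equiv), N,N'-dicyclohexylcarbodiimide (DCC, 1.1 equiv), 4-(dimethylamino)pyridine (DMAP, 1.2 equiv), CH2Cl2, 0 °C to rt; cold 0.5 M HCl wash
Reagents that add atoms: none
Why: Carbodiimide-mediated O-acylation of the most acidic hydroxy group (the trione enol) followed by DMAP-mediated O-to-C acyl migration (Fries-type rearrangement of 1,3-dione enol esters) should place the acetyl group on the only free ring carbon, where the chelated enolised beta-triketone is the thermodynamic sink, and the quaternary stereocentre, having no acidic hydrogen, is not affected.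

**Compound list**
1 | 3-methylpentane-2,4-dione | CC(=O)C(C)C(C)=O | starting material
2 | geranyl bromide, (2E)-1-bromo-3,7-dimethylocta-2,6-diene | BrC/C=C(\C)CCC=C(C)C | starting material
3 | 3-[(2E)-3,7-dimethylocta-2,6-dien-1-yl]-3-methylpentane-2,4-dione | CC(=O)C(C)(C/C=C(\C)CCC=C(C)C)C(C)=O | intermediate
4 | dimethyl carbonate | COC(=O)OC | starting material
5 | dilithium bis-enolate of 3, dilithium 3-geranyl-3-methylpenta-1,4-diene-2,4-diolate (formed in the flask, step 2) | [Li+].[Li+].C=C([O-])C(C)(C/C=C(\C)CCC=C(C)C)C(=C)[O-] | intermediate
6 | methyl (6E)-4-acetyl-4,7,11-trimethyl-3-oxododeca-6,10-dienoate, racemic (formed in the flask, step 2) | COC(=O)CC(=O)C(C)(C/C=C(\C)CCC=C(C)C)C(C)=O | intermediate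
7 | 2-[(2E)-3,7-dimethylocta-2,6-dien-1-yl]-2-methylcyclohexane-1,3,5-trione (achiral) | CC1(C/C=C(\C)CCC=C(C)C)C(=O)CC(=O)CC1=O | intermediate
8 | phloroglucinol | Oc1cc(O)cc(O)c1 | starting material
9 | butanoyl chloride | CCCC(=O)Cl | starting material
10 | 1-(2,4,6-trihydroxyphenyl)butan-1-one | CCCC(=O)c1c(O)cc(O)cc1O | intermediate
11 | 3-methylbut-2-enal | CC(C)=CC=O | starting material
12 | 2-butanoyl-3,5-dihydroxy-6-(3-methylbut-2-en-1-ylidene)cyclohexa-2,4-dien-1-one (formed in the flask, step 4) | CCCC(=O)C1=C(O)C=C(O)C(=CC=C(C)C)C1=O | intermediate
13 | 1-(5,7-dihydroxy-2,2-dimethyl-2H-chromen-8-yl)butan-1-one | CCCC(=O)c1c(O)cc(O)c2c1OC(C)(C)C=C2 | intermediate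
14 | N,N-dimethylmethyleneiminium iodide | C=[N+](C)C.[I-] | starting material
15 | 1-{6-[(dimethylamino)methyl]-5,7-dihydroxy-2,2-dimethyl-2H-chromen-8-yl}butan-1-one | CCCC(=O)c1c(O)c(CN(C)C)c(O)c2c1OC(C)(C)C=C2 | intermediate
16 | 8-butanoyl-7-hydroxy-2,2-dimethyl-6-methylidene-2H-chromen-5(6H)-one, o-quinone methide (formed in the flask, step 6) | CCCC(=O)C1=C(O)C(=C)C(=O)C2=C1OC(C)(C)C=C2 | intermediate
17 | 1-{5,7-dihydroxy-2,2-dimethyl-6-[(4-methylbenzenesulfonyl)methyl]-2H-chromen-8-yl}butan-1-one (formed in the flask, step 6, carried on as its toluene solution) | CCCC(=O)c1c(O)c(CS(=O)(=O)c3ccc(C)cc3)c(O)c2c1OC(C)(C)C=C2 | intermediate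
18 | (4S)-2-[(8-butanoyl-5,7-dihydroxy-2,2-dimethyl-2H-chromen-6-yl)methyl]-4-[(2E)-3,7-dimethylocta-2,6-dien-1-yl]-3,5-dihydroxy-4-methylcyclohexa-2,5-dien-1-one | CCCC(=O)c1c(O)c(CC2=C(O)[C@@](C)(C/C=C(\C)CCC=C(C)C)C(O)=CC2=O)c(O)c2c1OC(C)(C)C=C2 | intermediate
19 | acetic acid | CC(=O)O | starting material
20 | O-acetate of 18 at the enol oxygen next to the ring CH, configuration at the quaternary carbon as in 18 (formed in the flask, step 7) | CCCC(=O)c1c(O)c(CC2=C(O)[C@@](C)(C/C=C(\C)CCC=C(C)C)C(OC(C)=O)=CC2=O)c(O)c2c1OC(C)(C)C=C2 | intermediate
21 | (4R)-2-acetyl-6-[(8-butanoyl-5,7-dihydroxy-2,2-dimethyl-2H-chromen-6-yl)methyl]-4-[(2E)-3,7-dimethylocta-2,6-dien-1-yl]-3,5-dihydroxy-4-methylcyclohexa-2,5-dien-1-one | CCCC(=O)c1c(O)c(CC2=C(O)[C@@](C)(C/C=C(\C)CCC=C(C)C)C(O)=C(C(C)=O)C2=O)c(O)c2c1OC(C)(C)C=C2 | target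

**Step count**
Total: 7 steps. Longest linear sequence: 5 steps (steps 3 to 7, from phloroglucinol); the trione branch (steps 1 and 2) joins at step 6.

**Steps most likely to fail**

Step 6 (labelled step). The catalyst may discriminate poorly between the two enantiotopic enol carbons, and the sodium enolate may react uncatalysed at the phase boundary; either would erode the enantiomeric purity. Dimethylamine carried over from the first stage would release the quinone methide beside an achiral ammonium counter-ion and have the same effect. A second alkylation of the trione ring and base-induced retro-Michael scrambling of the bridge are further risks. The fallback sets out from Mannich base 15 and trione 7. Heating the two in toluene eliminates the amine and gives, by uncatalysed Michael addition to 16, the racemic coupled phenol F1; this is the established thermal way to methylene-bridged acylphloroglucinol dimers. Preparative chromatography on a polysaccharide-based chiral stationary phase then separates the enantiomers; the unwanted (4R)-enantiomer F2 is set aside and the route is rejoined at 18.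

Step 2. Double enolisation may be incomplete, proton transfer from the beta-keto ester may quench the second enolate before ring closure, closure may occur through oxygen to an enol lactone, or a second intermolecular acylation may compete. The fallback builds the same ring by a [4+2] Claisen sequence and sets out from geranyl bromide 2. Purchased methyl 2-methyl-3-oxobutanoate is alkylated with 2 (K2CO3, acetone) to give methyl 2-geranyl-2-methyl-3-oxobutanoate F3. Its kinetic lithium enolate (LiN(iPr)2, THF, −78 °C) is acylated with N-methoxy-N-methylacetamide to give methyl 2-geranyl-2-methyl-3,5-dioxohexanoate F4. The dianion of F4 (LiN(iPr)2, 2.2 equiv) attacks the ester through its terminal carbon in an intramolecular Claisen condensation, and acidic work-up returns to the route at 7.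

Step 7. The phenols may be acetylated in competition with the enol, the O-to-C migration may stall, or the base may trigger retro-Michael scrambling of the bridge. The fallback sets out from 18 and gives up chemoselectivity on purpose. Excess Ac2O with Et3N and DMAP in CH2Cl2 acetylates both phenols and drives the acyl migration on the trione ring, giving the 5,7-di-O-acetate of 21 F5. Brief methanolysis (K2CO3, MeOH, 0 °C) then cleaves the aryl acetates, and any enol acetate, leaving the C-acetyl group in place and arriving at 21.

**Further compounds**
F1 | step 6 | racemic 2-[(8-butanoyl-5,7-dihydroxy-2,2-dimethyl-2H-chromen-6-yl)methyl]-4-geranyl-3,5-dihydroxy-4-methylcyclohexa-2,5-dien-1-one | CCCC(=O)c1c(O)c(CC2=C(O)C(C)(C/C=C(\C)CCC=C(C)C)C(O)=CC2=O)c(O)c2c1OC(C)(C)C=C2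
F2 | step 6 | (4R)-enantiomer of 18 | CCCC(=O)c1c(O)c(CC2=C(O)[C@](C)(C/C=C(\C)CCC=C(C)C)C(O)=CC2=O)c(O)c2c1OC(C)(C)C=C2
F3 | step 2 | methyl 2-[(2E)-3,7-dimethylocta-2,6-dien-1-yl]-2-methyl-3-oxobutanoate, racemic | COC(=O)C(C)(C/C=C(\C)CCC=C(C)C)C(C)=O
F4 | step 2 | methyl 2-[(2E)-3,7-dimethylocta-2,6-dien-1-yl]-2-methyl-3,5-dioxohexanoate, racemic | COC(=O)C(C)(C/C=C(\C)CCC=C(C)C)C(=O)CC(C)=O
F5 | step 7 | 5,7-di-O-acetate of 21, configuration as in 21 | CCCC(=O)c1c(OC(C)=O)c(CC2=C(O)[C@@](C)(C/C=C(\C)CCC=C(C)C)C(O)=C(C(C)=O)C2=O)c(OC(C)=O)c2c1OC(C)(C)C=C2
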